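Assumption: the target has no stereocentres and is achiral, so "single enantiomer" needs no stereocontrol; the task reduces to regiocontrol and chemoselectivity.

**Retrosynthetic overview**
1. Target 21 comes from tribenzyl-protected tridepside 20 by one global hydrogenolysis.
2. 20 comes from ring A acid 18 and benzyl lecanorate 10, by acylation of the only phenol of 10 that is not hydrogen-bonded to an ortho carbonyl.
3. Key disconnection: the B–C depside is not cut at the ester C–O bond between two finished arenes. Ring B is cut across its C2–C7 aldol bond to the acyclic aryl triketo ester 9, made by trapping acylketene 8 (from diketo-dioxinone 5) with the free para-phenol of benzyl orsellinate 7.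
4. 5 comes from dioxinone 1 by two C-acylations; 7 comes from orsellinic acid 6 by carboxylate benzylation; 18 comes from orcylaldehyde 11 (O-methylation, Dakin, benzylation, Vilsmeier, Pinnick).
5. Ring order: ring C (purchased arene 6), then ring B (formed de novo on the ring C phenol), then ring A (purchased arene 11, attached last).

**Route**

Step 1
Reactants: 1 2,2,6-trimethyl-4H-1,3-dioxin-4-one
Product: 3 2,2-dimethyl-6-(2-oxopropyl)-4H-1,3-dioxin-4-one, via lithium dienolate 2 (not isolated)
Conditions: 1 (2 equiv), LiN(SiMe3)2 (2 equiv), THF, −78 °C; AcCl (1 equiv), −78 → 0 °C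
Reagents that add atoms: acetyl chloride CC(=O)Cl
Why: Kinetic γ-deprotonation of the vinylogous ester gives dienolate 2, which undergoes crossed Claisen-type γ-C-acylation, the second equivalent of dienolate deprotonating the more acidic product and so preventing double acylation.

Step 2
Reactants: 3 2,2-dimethyl-6-(2-oxopropyl)-4H-1,3-dioxin-4-one
Product: 5 6-(2,4-dioxopentyl)-2,2-dimethyl-4H-1,3-dioxin-4-one, via dilithium dianion 4 (not isolated)
Conditions: LiN(i-Pr)2 (2.2 equiv), THF, −78 °C; MeC(O)N(OMe)Me, −78 → −20 °C; then aq. HCl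
Reagents that add atoms: N-methoxy-N-methylacetamide CC(=O)N(C)OC
Why: Huckin–Weiler-type dianion Claisen condensation: the terminal, most basic carbon of dianion 4 is acylated by the Weinreb amide, whose chelated tetrahedral adduct prevents over-addition.

Step 3
Reactants: 6 2,4-dihydroxy-6-methylbenzoic acid (orsellinic acid)
Product: 7 benzyl 2,4-dihydroxy-6-methylbenzoate (benzyl orsellinate)
Conditions: BnBr (1.05 equiv), KHCO3 (1.1 equiv), DMF, rt
Reagents that add atoms: benzyl bromide BrCc1ccccc1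
Why: Carboxylate O-alkylation (SN2): hydrogencarbonate deprotonates only the carboxylic acid, so the phenols are not benzylated, and the mild temperature avoids decarboxylation.

Step 4
Reactants: 5 6-(2,4-dioxopentyl)-2,2-dimethyl-4H-1,3-dioxin-4-one (1.2 equiv); 7 benzyl 2,4-dihydroxy-6-methylbenzoate
Product: 10 benzyl 4-[(2,4-dihydroxy-6-methylbenzoyl)oxy]-2-hydroxy-6-methylbenzoate (benzyl lecanorate), via acylketene 8 (not isolated), via aryl triketo ester 9 (not isolated)
Conditions: PhMe, 110 °C; then Et3N (0.2 equiv), CH2Cl2, rt; then CF3CO2H (1 equiv), rt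
Reagents that add atoms: none
Why: Thermal retro-hetero-Diels–Alder loss of acetone gives acylketene 8, the non-chelated para-hydroxyl of 7 adds to it, and aryl triketo ester 9 closes by intramolecular aldol condensation of C2 onto the C7 ketone and dehydrates to the arene (biomimetic polyketide aromatisation), the non-nucleophilic amine in an aprotic solvent sparing the aryl ester and favouring aldol over Claisen or pyrone closure.

Step 5
Reactants: 11 2,4-dihydroxy-6-methylbenzaldehyde
Product: 12 2-hydroxy-4-methoxy-6-methylbenzaldehyde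
Conditions: MeI (1.05 equiv), K2CO3 (1.1 equiv), acetone, rt → 50 °C
Reagents that add atoms: iodomethane CI
Why: Williamson etherification is selective for the 4-OH because the 2-OH is held in a strong hydrogen bond to the aldehyde and is less acidic and less nucleophilic.

Step 6
Reactants: 12 2-hydroxy-4-methoxy-6-methylbenzaldehyde
Product: 14 5-methoxy-3-methylbenzene-1,2-diol, via aryl formate 13 (not isolated)
Conditions: H2O2 (30% aq.), NaOH, THF/H2O, 0 °C → rt, N2; then aq. HCl
Reagents that add atoms: hydrogen peroxide OO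
Why: Dakin oxidation: hydroperoxide adds to the aldehyde, the electron-rich aryl group migrates to oxygen to give formate 13, and in situ hydrolysis gives the catechol.

Step 7
Reactants: 14 5-methoxy-3-methylbenzene-1,2-diol
Product: 15 1,2-bis(benzyloxy)-5-methoxy-3-methylbenzene
Conditions: BnBr (2.3 equiv), K2CO3, DMF, 60 °C, N2
Reagents that add atoms: benzyl bromide BrCc1ccccc1
Why: Double Williamson benzylation caps the air-sensitive catechol with groups that leave in the final hydrogenolysis.

Step 8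
Reactants: 15 1,2-bis(benzyloxy)-5-methoxy-3-methylbenzene
Product: 17 3,4-bis(benzyloxy)-6-methoxy-2-methylbenzaldehyde, via iminium chloride 16 (not isolated)
Conditions: POCl3, DMF, 0 → 70 °C; then ice–water
Reagents that add atoms: N,N-dimethylformamide CN(C)C=O; water O
Why: Vilsmeier–Haack formylation goes to the carbon para to the 1-benzyloxy group and ortho to the methoxy group (the same preference as in 3,5-dimethoxytoluene and 1,2,4-trialkoxybenzenes), not to the carbon flanked by two alkoxy groups.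

Step 9
Reactants: 17 3,4-bis(benzyloxy)-6-methoxy-2-methylbenzaldehyde
Product: 18 3,4-bis(benzyloxy)-6-methoxy-2-methylbenzoic acid
Conditions: NaClO2, NaH2PO4, 2-methyl-2-butene, t-BuOH/H2O, rt
Reagents that add atoms: sodium chlorite [Na+].[O-]Cl=O
Why: Pinnick oxidation converts the hindered electron-rich aldehyde to the acid while the alkene scavenger removes hypochlorous acid before it can chlorinate the ring.

Step 10
Reactants: 18 3,4-bis(benzyloxy)-6-methoxy-2-methylbenzoic acid; 10 benzyl 4-[(2,4-dihydroxy-6-methylbenzoyl)oxy]-2-hydroxy-6-methylbenzoate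
Product: 20 benzyl 4-[(4-{[3,4-bis(benzyloxy)-6-methoxy-2-methylbenzoyl]oxy}-2-hydroxy-6-methylbenzoyl)oxy]-2-hydroxy-6-methylbenzoate, via mixed anhydride 19 (not isolated)
Conditions: (CF3CO)2O (4 equiv), PhMe, rt
Reagents that add atoms: none
Why: Mixed-anhydride depside esterification: the trifluoroacetic mixed anhydride 19 of the electron-rich 2,6-disubstituted acid is an acylium-like donor that acylates the ring B 4-OH, the only phenol of 10 not deactivated by a hydrogen bond to an ortho carbonyl.

Step 11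
Reactants: 20 benzyl 4-[(4-{[3,4-bis(benzyloxy)-6-methoxy-2-methylbenzoyl]oxy}-2-hydroxy-6-methylbenzoyl)oxy]-2-hydroxy-6-methylbenzoate
Product: 21 4-[(4-{[3,4-dihydroxy-6-methoxy-2-methylbenzoyl]oxy}-2-hydroxy-6-methylbenzoyl)oxy]-2-hydroxy-6-methylbenzoic acid (target)
Conditions: H2 (1 atm), 10% Pd/C, EtOAc/THF, rt
Reagents that add atoms: none
Why: Heterogeneous catalytic hydrogenolysis cleaves the benzyl ester and both benzyl ethers while the two aryl ester linkages are inert, releasing the acid and the catechol.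

**Compound list**
1 | 2,2,6-trimethyl-4H-1,3-dioxin-4-one | CC1=CC(=O)OC(C)(C)O1 | starting material
2 | lithium 2,2-dimethyl-6-methylidene-6H-1,3-dioxin-4-olate (lithium dienolate of 1) | C=C1C=C([O-])OC(C)(C)O1.[Li+] | intermediate
3 | 2,2-dimethyl-6-(2-oxopropyl)-4H-1,3-dioxin-4-one | CC(=O)CC1=CC(=O)OC(C)(C)O1 | intermediate
4 | dilithium 2,2-dimethyl-6-(2-oxidoprop-2-en-1-ylidene)-6H-1,3-dioxin-4-olate (dianion of 3) | C=C([O-])C=C1C=C([O-])OC(C)(C)O1.[Li+].[Li+] | intermediate
5 | 6-(2,4-dioxopentyl)-2,2-dimethyl-4H-1,3-dioxin-4-one | CC(=O)CC(=O)CC1=CC(=O)OC(C)(C)O1 | intermediate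
6 | 2,4-dihydroxy-6-methylbenzoic acid (orsellinic acid) | Cc1cc(O)cc(O)c1C(=O)O | starting material
7 | benzyl 2,4-dihydroxy-6-methylbenzoate (benzyl orsellinate) | Cc1cc(O)cc(O)c1C(=O)OCc1ccccc1 | intermediate
8 | oct-1-ene-1,3,5,7-tetrone (3,5-dioxohexanoylketene) | CC(=O)CC(=O)CC(=O)C=C=O | intermediate
9 | benzyl 2-hydroxy-6-methyl-4-[(3,5,7-trioxooctanoyl)oxy]benzoate | CC(=O)CC(=O)CC(=O)CC(=O)Oc1cc(C)c(C(=O)OCc2ccccc2)c(O)c1 | intermediate
10 | benzyl 4-[(2,4-dihydroxy-6-methylbenzoyl)oxy]-2-hydroxy-6-methylbenzoate (benzyl lecanorate) | Cc1cc(O)cc(O)c1C(=O)Oc1cc(C)c(C(=O)OCc2ccccc2)c(O)c1 | intermediate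
11 | 2,4-dihydroxy-6-methylbenzaldehyde | Cc1cc(O)cc(O)c1C=O | starting material
12 | 2-hydroxy-4-methoxy-6-methylbenzaldehyde | COc1cc(C)c(C=O)c(O)c1 | intermediate
13 | 2-hydroxy-4-methoxy-6-methylphenyl formate | COc1cc(C)c(OC=O)c(O)c1 | intermediate
14 | 5-methoxy-3-methylbenzene-1,2-diol | COc1cc(C)c(O)c(O)c1 | intermediate
15 | 1,2-bis(benzyloxy)-5-methoxy-3-methylbenzene | COc1cc(C)c(OCc2ccccc2)c(OCc2ccccc2)c1 | intermediate
16 | N-{[3,4-bis(benzyloxy)-6-methoxy-2-methylphenyl]methylidene}-N-methylmethanaminium chloride | COc1cc(OCc2ccccc2)c(OCc2ccccc2)c(C)c1C=[N+](C)C.[Cl-] | intermediate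
17 | 3,4-bis(benzyloxy)-6-methoxy-2-methylbenzaldehyde | COc1cc(OCc2ccccc2)c(OCc2ccccc2)c(C)c1C=O | intermediate
18 | 3,4-bis(benzyloxy)-6-methoxy-2-methylbenzoic acid | COc1cc(OCc2ccccc2)c(OCc2ccccc2)c(C)c1C(=O)O | intermediate
19 | 3,4-bis(benzyloxy)-6-methoxy-2-methylbenzoic trifluoroacetic anhydride | COc1cc(OCc2ccccc2)c(OCc2ccccc2)c(C)c1C(=O)OC(=O)C(F)(F)F | intermediate
20 | benzyl 4-[(4-{[3,4-bis(benzyloxy)-6-methoxy-2-methylbenzoyl]oxy}-2-hydroxy-6-methylbenzoyl)oxy]-2-hydroxy-6-methylbenzoate | COc1cc(OCc2ccccc2)c(OCc2ccccc2)c(C)c1C(=O)Oc1cc(C)c(C(=O)Oc2cc(C)c(C(=O)OCc3ccccc3)c(O)c2)c(O)c1 | intermediate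
21 | 4-[(4-{[3,4-dihydroxy-6-methoxy-2-methylbenzoyl]oxy}-2-hydroxy-6-methylbenzoyl)oxy]-2-hydroxy-6-methylbenzoic acid | COc1cc(O)c(O)c(C)c1C(=O)Oc1cc(C)c(C(=O)Oc2cc(C)c(C(=O)O)c(O)c2)c(O)c1 | target

**Totals**
Total step count: 11. Longest linear sequence: 7 steps (steps 5–11, from 11). The dioxinone branch is 5 steps (steps 1, 2, 4, 10, 11) and the ring C branch is 4 steps (steps 3, 4, 10, 11).

**Three steps most likely to fail, each with a fallback**

Step 4 (key step). The aryl triketo ester 9 carries a good leaving group, so Claisen closure or pyrone formation with loss of 7 can compete with the aldol aromatisation, and the ketene may also be trapped at the chelated 2-OH. The fallback sets out from 5 and 7 and comes back at 10; it aromatises ring B before the ester is made. Compound 5 is cyclised without ketene formation (Et3N, CH2Cl2, rt) to 7-hydroxy-2,2,5-trimethyl-4H-1,3-benzodioxin-4-one F1. This is silylated (TBSCl, imidazole, DMF) to 7-[(tert-butyldimethylsilyl)oxy]-2,2,5-trimethyl-4H-1,3-benzodioxin-4-one F2. Irradiation of F2 (300 nm, CH2Cl2) in the presence of 7 expels acetone and gives the quinoketene 3-[(tert-butyldimethylsilyl)oxy]-5-methyl-6-(oxomethylidene)cyclohexa-2,4-dien-1-one F3. F3 acylates the 4-OH of 7 to give benzyl 4-({4-[(tert-butyldimethylsilyl)oxy]-2-hydroxy-6-methylbenzoyl}oxy)-2-hydroxy-6-methylbenzoate F4. HF·pyridine in THF removes the silyl group and returns 10.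

Step 8. Formylation of 15 could occur in part at the other free ring carbon (between methoxy and benzyloxy), giving a regioisomer that is hard to separate. The fallback sets out from 12 and comes back at 18; it fixes the regiochemistry on the free phenol and brings in the carboxyl carbon as CO2. NBS in MeCN at 0 °C brominates 12 para to the free hydroxyl to give 3-bromo-6-hydroxy-4-methoxy-2-methylbenzaldehyde F5, whose substitution pattern can be confirmed by NOE before material is committed. Dakin oxidation (H2O2, NaOH) gives 4-bromo-5-methoxy-3-methylbenzene-1,2-diol F6. Benzylation (BnBr, K2CO3, DMF) gives 1,2-bis(benzyloxy)-4-bromo-5-methoxy-3-methylbenzene F7. Bromine–lithium exchange (n-BuLi, THF, −78 °C) gives [3,4-bis(benzyloxy)-6-methoxy-2-methylphenyl]lithium F8, which is quenched with CO2 and acidified with aq. HCl to give 18.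

Step 10. A hindered 2,6-disubstituted acid must acylate one of three free phenols of 10, and trifluoroacetylation or over-acylation could erode the yield. The fallback sets out from 18 (with 5 and 7) and comes back at 20; it inverts the order of assembly so that ring A is attached to a ring B partner with a single phenol. Compound 5 is converted to 7-hydroxy-2,2,5-trimethyl-4H-1,3-benzodioxin-4-one F1 as in the fallback to step 4. F1 is esterified with 18 ((CF3CO)2O, PhMe, rt) to give 2,2,5-trimethyl-4-oxo-4H-1,3-benzodioxin-7-yl 3,4-bis(benzyloxy)-6-methoxy-2-methylbenzoate F9. Irradiation of F9 (300 nm, CH2Cl2) with 7 gives the quinoketene 5-methyl-3-oxo-4-(oxomethylidene)cyclohexa-1,5-dien-1-yl 3,4-bis(benzyloxy)-6-methoxy-2-methylbenzoate F10, which is trapped by the 4-OH of 7 to give 20 directly.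

**Further compounds**
F1 | step 4 | 7-hydroxy-2,2,5-trimethyl-4H-1,3-benzodioxin-4-one | Cc1cc(O)cc2c1C(=O)OC(C)(C)O2
F2 | step 4 | 7-[(tert-butyldimethylsilyl)oxy]-2,2,5-trimethyl-4H-1,3-benzodioxin-4-one | Cc1cc(O[Si](C)(C)C(C)(C)C)cc2c1C(=O)OC(C)(C)O2
F3 | step 4 | 3-[(tert-butyldimethylsilyl)oxy]-5-methyl-6-(oxomethylidene)cyclohexa-2,4-dien-1-one | O=C=C1C(=O)C=C(O[Si](C)(C)C(C)(C)C)C=C1C
F4 | step 4 | benzyl 4-({4-[(tert-butyldimethylsilyl)oxy]-2-hydroxy-6-methylbenzoyl}oxy)-2-hydroxy-6-methylbenzoate | Cc1cc(O[Si](C)(C)C(C)(C)C)cc(O)c1C(=O)Oc1cc(C)c(C(=O)OCc2ccccc2)c(O)c1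
F5 | step 8 | 3-bromo-6-hydroxy-4-methoxy-2-methylbenzaldehyde | COc1cc(O)c(C=O)c(C)c1Br
F6 | step 8 | 4-bromo-5-methoxy-3-methylbenzene-1,2-diol | COc1cc(O)c(O)c(C)c1Br
F7 | step 8 | 1,2-bis(benzyloxy)-4-bromo-5-methoxy-3-methylbenzene | COc1cc(OCc2ccccc2)c(OCc2ccccc2)c(C)c1Br
F8 | step 8 | [3,4-bis(benzyloxy)-6-methoxy-2-methylphenyl]lithium | COc1cc(OCc2ccccc2)c(OCc2ccccc2)c(C)c1[Li]
F9 | step 10 | 2,2,5-trimethyl-4-oxo-4H-1,3-benzodioxin-7-yl 3,4-bis(benzyloxy)-6-methoxy-2-methylbenzoate | COc1cc(OCc2ccccc2)c(OCc2ccccc2)c(C)c1C(=O)Oc1cc(C)c2C(=O)OC(C)(C)Oc2c1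
F10 | step 10 | 5-methyl-3-oxo-4-(oxomethylidene)cyclohexa-1,5-dien-1-yl 3,4-bis(benzyloxy)-6-methoxy-2-methylbenzoate | COc1cc(OCc2ccccc2)c(OCc2ccccc2)c(C)c1C(=O)OC1=CC(=O)C(=C=O)C(C)=C1
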